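The retrosynthesis cuts, in order: the two S–O bonds and the 4′-O protecting group; the C3′–CHO bond; the C9–C11 bond together with the C8–H bond (a C9 vinyl nucleophile plus an ArCH=N electrophile); the auxiliary C2–CO2Et bond; the C3–C4 bond of ring A; and the C10–C1 and C10–CH3 bonds.
The enabling feature is that ring B (C5–C10) is the carvone ring. The carvone carbonyl carbon is C9, the methyl-bearing alkene carbon is C8, then come C7, C6, C5 and the α′-methylene C10. The isopropenyl carbon on C5 is C4 and already carries one geminal methyl, so ring A lacks only C1–C3 and the C3–C4 bond.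
In the forward direction ring B is bought and C10 is made quaternary by two alkylations (methyl, then a C1–C3 acrylate arm). Ring A closes by a radical C3–C4 bond, the ester is excised and the C9 ketone becomes a vinyl iodide. The arene is then joined at C9–C11, formylated, sulfated and unmasked.
C5 comes from (R)-carvone. C10, and with it the trans ring fusion, comes from alkylation anti to the isopropenyl group. C8 and the E C9=C11 bond come from a suprafacial allylic diazene retro-ene on the α face, steered by the axial C10 methyl.

Key step: step 3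

Numbering: drimane numbers are used for the terpene (decalin C1–C10, C11 the benzylidene carbon). Primed numbers are used for the arene: C1′ bears C11, oxygen sits at C2′, C4′ and C5′, CHO at C3′ and H at C6′. Centres that are erased later carry no descriptor (C6 of 2, C2 of 5–7, C8 of 9 and 10).
Assumption: the sulfate half-esters of 24 and 25 are written in the acid form of the target formula. In the flask they would be pyridinium or sodium salts, and the acid form is released only at the very end on a cold H+ resin.

Step 1
Reactants: 1 (R)-(−)-carvone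
Product: 2 (5R)-6-methylcarvone (C6 epimers)
Conditions: LDA, THF, −78 °C; MeI, −78 → −20 °C
Reagents that add atoms: iodomethane, CI
Why: Kinetic deprotonation of the enone takes place at the α′-methylene (future C10) and the cross-conjugated enolate is C-methylated (enolate alkylation), the new centre needing no control because it is flattened again in step 2.

Step 2
Reactants: 2 (5R)-6-methylcarvone (C6 epimers); 3 ethyl 2-(bromomethyl)acrylate
Product: 4 ethyl 2-{[(1S,6S)-1,3-dimethyl-2-oxo-6-(prop-1-en-2-yl)cyclohex-3-en-1-yl]methyl}acrylate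
Conditions: LDA, THF, −78 → 0 °C; DMPU, 3, −78 °C → rt
Reagents that add atoms: none
Why: Re-enolisation gives the tetrasubstituted C9–C10 enolate whose one face is screened by the neighbouring isopropenyl group, so the very reactive allylic bromide (SN2 or SN2′, same product) should enter anti to it and set C10 as S with the acrylate arm trans to the isopropenyl group (diastereoselective enolate alkylation).

Step 3
Reactants: 4 ethyl 2-{[(1S,6S)-1,3-dimethyl-2-oxo-6-(prop-1-en-2-yl)cyclohex-3-en-1-yl]methyl}acrylate
Product: 5 ethyl (5S,10S)-9-oxo-11-nordrim-7-ene-2-carboxylate (C2 epimers)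
Conditions: Fe(acac)3 (30 mol %), PhSiH3, EtOH, 60 °C, 0.02 M, Ar
Reagents that add atoms: none
Why: An iron hydride formed from Fe(acac)3, PhSiH3 and EtOH transfers a hydrogen atom to the CH2 terminus of the isopropenyl group, which creates the second geminal methyl and a nucleophilic tertiary radical at C4. This radical adds to the unsubstituted acrylate terminus C3, and the resulting α-ester radical at C2 is reduced by iron(II) and protonated by ethanol, which returns iron(III). The closest known reaction type is the MHAT-initiated reductive olefin coupling (Giese addition) in its intramolecular form, which has been run on isopropenyl/acrylate pairs including carvone-derived ones. Ring A closes 6-endo-trig through the C3–C4 bond, whereas 5-exo attack at C2 would oppose the acrylate polarity, join two fully substituted carbons and leave a primary radical. No stereocentre of the target is made here: the trans fusion is already fixed by the trans C5 and C10 arms, which can meet only when both are equatorial, and C2 forms as an epimer mixture that step 5 erases. The step needs hydrogen-atom transfer at the isopropenyl group rather than at the enone or acrylate, which the electron-rich, unhindered 1,1-disubstituted alkene secures, and high dilution keeps the addition intramolecular.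

Step 4
Reactants: 5 ethyl (5S,10S)-9-oxo-11-nordrim-7-ene-2-carboxylate (C2 epimers)
Product: 6 (5S,10S)-9-oxo-11-nordrim-7-ene-2-carboxylic acid (C2 epimers)
Conditions: LiOH, THF–MeOH–H2O, rt → 40 °C; then 1 M HCl
Reagents that add atoms: lithium hydroxide, [Li+].[OH-]
Why: Saponification of an unhindered secondary ethyl ester proceeds under conditions that leave the trisubstituted enone and the non-epimerisable C5 and C10 centres untouched.

Step 5
Reactants: 6 (5S,10S)-9-oxo-11-nordrim-7-ene-2-carboxylic acid (C2 epimers)
Product: 8 (5S,10S)-11-nordrim-7-en-9-one, via Barton ester 7 (not isolated)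
Conditions: 1-hydroxypyridine-2(1H)-thione, DCC, DMAP (cat), CH2Cl2, 0 °C → rt, dark; then t-BuSH, hν (W lamp), rt
Reagents that add atoms: none
Why: Barton decarboxylation turns the thiohydroxamate ester into a secondary C2 radical that has no acceptor within reach and is capped by hydrogen transfer from the thiol, which removes the activating group and the stray C2 centre.

Step 6
Reactants: 8 (5S,10S)-11-nordrim-7-en-9-one
Product: 9 (5S,10S)-11-nordriman-9-one (C8 epimers)
Conditions: H2 (1 atm), 10 % Pd/C, EtOAc, rt
Reagents that add atoms: none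
Why: Heterogeneous hydrogenation saturates only the conjugated C7=C8 bond, and the C8 configuration is irrelevant because this carbon becomes sp2 again in step 8.

Step 7
Reactants: 9 (5S,10S)-11-nordriman-9-one (C8 epimers)
Product: 10 (5S,10S)-11-nordriman-9-one hydrazone
Conditions: N2H4·H2O (excess), Et3N, n-BuOH, 120 °C
Reagents that add atoms: hydrazine (as hydrate), NN
Why: Condensation with the small nucleophile hydrazine under forcing conditions is the established way to derivatise 2,2,6-trisubstituted cyclohexanones, and the large excess suppresses azine formation.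

Step 8
Reactants: 10 (5S,10S)-11-nordriman-9-one hydrazone
Product: 11 (5S,10S)-9-iodo-11-nordrim-8-ene
Conditions: I2, 1,1,3,3-tetramethylguanidine, THF–Et2O, 0 °C → rt
Reagents that add atoms: iodine, II
Why: In the Barton vinyl iodide synthesis the hydrazone is oxidised to the diazoalkane, iodinated and stripped of N2, and since C10 is quaternary the only proton that can leave is H8, so the tetrasubstituted C8=C9 iodide is the sole regioisomer.

Step 9
Reactants: 12 2,4,5-trihydroxybenzaldehyde
Product: 13 2,5-dihydroxy-4-(4-methoxybenzyloxy)benzaldehyde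
Conditions: PMBCl (1 equiv), NaHCO3, NaI (cat), DMF, 40 °C, Ar
Reagents that add atoms: 4-methoxybenzyl chloride, COc1ccc(CCl)cc1
Why: With a weak base only the most acidic phenol, the 4-OH para to the formyl group, is ionised while the 2-OH is locked in a hydrogen bond and the 5-OH is not activated, so the Williamson etherification should mark exactly the oxygen that stays unsulfated (known regioselectivity of 2,4- and 3,4-dihydroxybenzaldehydes).

Step 10
Reactants: 13 2,5-dihydroxy-4-(4-methoxybenzyloxy)benzaldehyde
Product: 14 4-(4-methoxybenzyloxy)-2,5-bis(methoxymethoxy)benzaldehyde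
Conditions: NaH, MOMCl, DMF, 0 °C → rt
Reagents that add atoms: chloromethyl methyl ether, COCCl
Why: Full deprotonation overrides the hydrogen bond at O2 and both phenoxides are alkylated to MOM acetals, which tolerate organolithiums and later direct the metalation.

Step 11
Reactants: 14 4-(4-methoxybenzyloxy)-2,5-bis(methoxymethoxy)benzaldehyde
Product: 15 (E)-tosylhydrazone of 14
Conditions: TsNHNH2, THF, rt
Reagents that add atoms: p-toluenesulfonyl hydrazide, Cc1ccc(cc1)S(=O)(=O)NN
Why: Aromatic aldehydes condense with tosylhydrazide without added acid, so the acetal and PMB groups are not at risk.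

Step 12
Reactants: 15 (E)-tosylhydrazone of 14
Product: 16 N-(tert-butyldimethylsilyl) tosylhydrazone of 14
Conditions: TBSOTf, Et3N, THF, −78 °C
Reagents that add atoms: tert-butyldimethylsilyl triflate, CC(C)(C)[Si](C)(C)OS(=O)(=O)C(F)(F)F
Why: N-Silylation removes the only acidic proton of the hydrazone, so that an organolithium can add to the C=N bond instead of deprotonating it, and the amine buffer at low temperature protects the MOM acetals.

Step 13
Reactants: 11 (5S,10S)-9-iodo-11-nordrim-8-ene; 16 N-(tert-butyldimethylsilyl) tosylhydrazone of 14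
Product: 19 (5S,8S,10S,9(11)E)-11-[4-(4-methoxybenzyloxy)-2,5-bis(methoxymethoxy)phenyl]drim-9(11)-ene, via vinyllithium 17 (not isolated), via allylic diazene 18 (not isolated)
Conditions: 11, t-BuLi (2 equiv), Et2O, −78 °C; 16, THF, −78 °C; AcOH, CF3CH2OH, −78 → 23 °C
Reagents that add atoms: none
Why: Iodine–lithium exchange gives the C9 vinyllithium, whose 1,2-addition to the N-silyl tosylhydrazone followed by sulfinate loss and protodesilylation delivers an allylic diazene (organolithium/silyl tosylhydrazone reductive coupling with allylic diazene rearrangement); the bulky N–N(TBS)Ts arm should take the open α sector anti to the axial C10 methyl with H11 turned towards C10, so the suprafacial retro-ene puts hydrogen on the α face of C8 (8β-methyl, 8S) and leaves the aryl group cis to C8, which is the E C9=C11 alkene.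

Step 14
Reactants: 19 (5S,8S,10S,9(11)E)-11-[4-(4-methoxybenzyloxy)-2,5-bis(methoxymethoxy)phenyl]drim-9(11)-ene
Product: 21 3′-carbaldehyde of 19, via aryllithium 20 (not isolated)
Conditions: n-BuLi, TMEDA, THF, −78 → −10 °C; DMF, −78 °C → rt; H2O
Reagents that add atoms: N,N-dimethylformamide, CN(C)C=O
Why: In this directed ortho-metalation C3′–H lies between two oxygen donors (2′-OMOM and 4′-OPMB) and is lithiated by their cooperative effect in preference to C6′–H, which has one donor and the bulky alkenyl neighbour, and DMF then delivers the formyl group.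

Step 15
Reactants: 21 3′-carbaldehyde of 19
Product: 23 (5S,8S,10S,9(11)E)-11-[3-formyl-2,5-dihydroxy-4-(4-methoxybenzyloxy)phenyl]drim-9(11)-ene, via bis-silyl ether 22 (not isolated)
Conditions: TMSOTf, 2,2′-bipyridyl, CH2Cl2, 0 °C → rt; then H2O
Reagents that add atoms: none
Why: The silyl triflate/bipyridyl pair converts aromatic MOM acetals through bipyridinium salts into aryl silyl ethers that hydrolyse on addition of water, and because the medium never turns acidic the PMB ether survives and the freed 2′-phenol cannot add to the C9=C11 bond.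

Step 16
Reactants: 23 (5S,8S,10S,9(11)E)-11-[3-formyl-2,5-dihydroxy-4-(4-methoxybenzyloxy)phenyl]drim-9(11)-ene
Product: 24 2′,5′-bis(hydrogen sulfate) of 23
Conditions: SO3·pyridine (excess), pyridine, rt → 40 °C, Ar
Reagents that add atoms: sulfur trioxide pyridine complex, O=S(=O)=O.c1ccncc1
Why: O-Sulfonation of phenols with the sulfur trioxide–amine complex is the standard route to hydroquinone disulfates, and with O4′ blocked only O2′ and O5′ can react while aldehyde and alkene are inert to the reagent.

Step 17
Reactants: 24 2′,5′-bis(hydrogen sulfate) of 23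
Product: 25 3-formyl-2-hydroxy-5-{(E)-[(2S,4aS,8aS)-2,5,5,8a-tetramethyloctahydronaphthalen-1(2H)-ylidene]methyl}benzene-1,4-diyl bis(hydrogen sulfate)
Conditions: DDQ, MeCN–pH 7 buffer, 0 °C → rt; then Dowex 50W (H+), H2O–MeOH, 0 °C, lyophilise at once
Reagents that add atoms: none
Why: Oxidative PMB cleavage with DDQ runs at neutral pH, where aryl sulfate monoesters are stable, and the arene now carries two sulfates and a formyl group and is therefore too electron-poor for its styrene or its allylic C8–H to be oxidised.

Compound list
1 | (R)-(−)-carvone | CC1=CC[C@@H](C(C)=C)CC1=O | starting material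
2 | (5R)-2,6-dimethyl-5-(prop-1-en-2-yl)cyclohex-2-en-1-one (6-methylcarvone, C6 epimers) | CC1=CC[C@@H](C(C)=C)C(C)C1=O | intermediate
3 | ethyl 2-(bromomethyl)acrylate | C=C(CBr)C(=O)OCC | starting material
4 | ethyl 2-{[(1S,6S)-1,3-dimethyl-2-oxo-6-(prop-1-en-2-yl)cyclohex-3-en-1-yl]methyl}acrylate | CC1=CC[C@@H](C(C)=C)[C@](C)(CC(=C)C(=O)OCC)C1=O | intermediate
5 | ethyl (5S,10S)-9-oxo-11-nordrim-7-ene-2-carboxylate (C2 epimers) | CC1=CC[C@H]2C(C)(C)CC(C(=O)OCC)C[C@]2(C)C1=O | intermediate
6 | (5S,10S)-9-oxo-11-nordrim-7-ene-2-carboxylic acid (C2 epimers) | CC1=CC[C@H]2C(C)(C)CC(C(=O)O)C[C@]2(C)C1=O | intermediate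
7 | 2-thioxopyridin-1(2H)-yl ester of 6 (Barton ester) | CC1=CC[C@H]2C(C)(C)CC(C(=O)ON3C=CC=CC3=S)C[C@]2(C)C1=O | intermediate
8 | (5S,10S)-11-nordrim-7-en-9-one | CC1=CC[C@H]2C(C)(C)CCC[C@]2(C)C1=O | intermediate
9 | (5S,10S)-11-nordriman-9-one (C8 epimers) | CC1CC[C@H]2C(C)(C)CCC[C@]2(C)C1=O | intermediate
10 | (5S,10S)-11-nordriman-9-one hydrazone | CC1CC[C@H]2C(C)(C)CCC[C@]2(C)C1=NN | intermediate
11 | (5S,10S)-9-iodo-11-nordrim-8-ene | CC1=C(I)[C@@]2(C)CCCC(C)(C)[C@@H]2CC1 | intermediate
12 | 2,4,5-trihydroxybenzaldehyde | O=Cc1cc(O)c(O)cc1O | starting material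
13 | 2,5-dihydroxy-4-(4-methoxybenzyloxy)benzaldehyde | O=Cc1cc(O)c(OCc2ccc(OC)cc2)cc1O | intermediate
14 | 4-(4-methoxybenzyloxy)-2,5-bis(methoxymethoxy)benzaldehyde | O=Cc1cc(OCOC)c(OCc2ccc(OC)cc2)cc1OCOC | intermediate
15 | (E)-tosylhydrazone of 14 | Cc1ccc(cc1)S(=O)(=O)N/N=C/c1cc(OCOC)c(OCc2ccc(OC)cc2)cc1OCOC | intermediate
16 | N-(tert-butyldimethylsilyl) tosylhydrazone of 14 | Cc1ccc(cc1)S(=O)(=O)N(/N=C/c1cc(OCOC)c(OCc2ccc(OC)cc2)cc1OCOC)[Si](C)(C)C(C)(C)C | intermediate
17 | (5S,10S)-11-nordrim-8-en-9-yllithium | CC1=C([Li])[C@@]2(C)CCCC(C)(C)[C@@H]2CC1 | intermediate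
18 | (5S,10S,11S)-11-aryl-11-diazenyldrim-8-ene (aryl as in 19) | CC1=C([C@H](N=N)c3cc(OCOC)c(OCc4ccc(OC)cc4)cc3OCOC)[C@@]2(C)CCCC(C)(C)[C@@H]2CC1 | intermediate
19 | (5S,8S,10S,9(11)E)-11-[4-(4-methoxybenzyloxy)-2,5-bis(methoxymethoxy)phenyl]drim-9(11)-ene | C[C@H]1CC[C@H]2C(C)(C)CCC[C@]2(C)/C1=C/c1cc(OCOC)c(OCc2ccc(OC)cc2)cc1OCOC | intermediate
20 | 3′-lithio derivative of 19 | C[C@H]1CC[C@H]2C(C)(C)CCC[C@]2(C)/C1=C/c1cc(OCOC)c(OCc2ccc(OC)cc2)c([Li])c1OCOC | intermediate
21 | 3′-carbaldehyde of 19 | C[C@H]1CC[C@H]2C(C)(C)CCC[C@]2(C)/C1=C/c1cc(OCOC)c(OCc2ccc(OC)cc2)c(C=O)c1OCOC | intermediate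
22 | 2′,5′-bis(trimethylsilyl) ether of 23 | C[C@H]1CC[C@H]2C(C)(C)CCC[C@]2(C)/C1=C/c1cc(O[Si](C)(C)C)c(OCc2ccc(OC)cc2)c(C=O)c1O[Si](C)(C)C | intermediate
23 | (5S,8S,10S,9(11)E)-11-[3-formyl-2,5-dihydroxy-4-(4-methoxybenzyloxy)phenyl]drim-9(11)-ene | C[C@H]1CC[C@H]2C(C)(C)CCC[C@]2(C)/C1=C/c1cc(O)c(OCc2ccc(OC)cc2)c(C=O)c1O | intermediate
24 | 2′,5′-bis(hydrogen sulfate) of 23 | C[C@H]1CC[C@H]2C(C)(C)CCC[C@]2(C)/C1=C/c1cc(OS(=O)(=O)O)c(OCc2ccc(OC)cc2)c(C=O)c1OS(=O)(=O)O | intermediate
25 | CNP0309628.1, 3-formyl-2-hydroxy-5-{(E)-[(2S,4aS,8aS)-2,5,5,8a-tetramethyloctahydronaphthalen-1(2H)-ylidene]methyl}benzene-1,4-diyl bis(hydrogen sulfate) | C[C@H]1CC[C@H]2C(C)(C)CCC[C@]2(C)/C1=C/c1cc(OS(=O)(=O)O)c(O)c(C=O)c1OS(=O)(=O)O | target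

Total step count: 17. Longest linear sequence: 13 steps (steps 1–8, then 13–17). The arene branch (steps 9–12) is made in parallel.

Steps most likely to fail

Step 13. The flanked, tetrasubstituted vinyllithium may add only sluggishly to the C=N bond. Part of the addition may also pass through the β-face arrangement, which would erode the relay of configuration from C10 through C11 to C8. The fallback sets out from 11 and 14 and rejoins the route at 19. Vinyllithium 17, made from 11 as before, is added to the far more electrophilic aldehyde 14 (THF, −78 °C). With the aryl group now the largest substituent and taking the open α sector, this should give the (11R)-allylic benzylic carbinol F1, and its C11 configuration can be checked and purified at this stage. Mitsunobu displacement with 2-nitrobenzenesulfonylhydrazide (PPh3, DEAD, THF, −30 °C → rt) inverts C11 to the N-allyl sulfonylhydrazine F2. On warming, F2 loses sulfinic acid to the same diazene 18, which gives 19.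

Step 17. Hydride abstraction from the PMB group may stall because its ether oxygen is tied to an electron-poor ring. Long exposure or the final acid exchange may then cost a sulfate. The fallback sets out from 23 and rejoins the route at 25, and it carries the sulfates as neutral diesters. Compound 23 is treated with isobutyl chlorosulfate (NaHMDS, THF, −78 °C → rt) to give the chromatographable bis(isobutyl sulfate) F3. Because sulfate diesters tolerate acid and no free 2′-phenol is present, the PMB group can then be removed by brief TFA/anisole treatment (CH2Cl2, 0 °C), which gives the phenol bis(isobutyl sulfate) F4. Sodium iodide in acetone (55 °C) dealkylates both diesters, and cold H+ exchange gives 25.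

Step 3. Hydrogen-atom transfer may be spread over the acrylate and the enone, or the tertiary radical may be reduced before it cyclises. The fallback sets out from 4 and rejoins the route at 5. It keeps the same C3–C4 bond and ring closure but makes the radical from a carbon–halogen bond. Markovnikov addition of HBr (AcOH, 0 °C) to the only electron-rich alkene gives the tertiary bromide F5. Slow addition of Bu3SnH/AIBN (PhH, 80 °C) generates the C4 radical for the same 6-endo Giese cyclisation to 5.

Further compounds
F1 | step 13 | (5S,10S,11R)-11-[4-(4-methoxybenzyloxy)-2,5-bis(methoxymethoxy)phenyl]drim-8-en-11-ol | CC1=C([C@@H](O)c3cc(OCOC)c(OCc4ccc(OC)cc4)cc3OCOC)[C@@]2(C)CCCC(C)(C)[C@@H]2CC1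
F2 | step 13 | (11S)-N-(11-aryldrim-8-en-11-yl)-2-nitrobenzenesulfonohydrazide | CC1=C([C@H](N(N)S(=O)(=O)c5ccccc5[N+](=O)[O-])c3cc(OCOC)c(OCc4ccc(OC)cc4)cc3OCOC)[C@@]2(C)CCCC(C)(C)[C@@H]2CC1
F3 | step 17 | 2′,5′-bis(isobutyl sulfate) of 23 | C[C@H]1CC[C@H]2C(C)(C)CCC[C@]2(C)/C1=C/c1cc(OS(=O)(=O)OCC(C)C)c(OCc2ccc(OC)cc2)c(C=O)c1OS(=O)(=O)OCC(C)C
F4 | step 17 | 2′,5′-bis(isobutyl sulfate) of the 4′-phenol | C[C@H]1CC[C@H]2C(C)(C)CCC[C@]2(C)/C1=C/c1cc(OS(=O)(=O)OCC(C)C)c(O)c(C=O)c1OS(=O)(=O)OCC(C)C
F5 | step 3 | hydrobromide of 4 (2-bromopropan-2-yl in place of isopropenyl) | CC1=CC[C@@H](C(C)(C)Br)[C@](C)(CC(=C)C(=O)OCC)C1=O
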